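**Plan**

1. Number the cyclohexane C1 (CH with the propanoic acid arm), C2 (quaternary), C3 (CHCH3), C4, C5, C6 (isopropylidene carbon). The retrosynthesis opens the ring at C5–C6 and C3–C4, so C4–C5 is excised as a vinyl unit; the C6–C1–C2–C3 chain is then cut at C1–C2 by a [3,3] shift, leading back to indole, propargyl bromide and monomethyl glutarate.
2. Forward: indole → (E)-trisubstituted allylic alcohol → allyl methyl glutarate → enantioselective Ireland–Claisen (C1–C2) → α-methylene ketone → tetrasubstituted enol triflate (isopropylidene in place) → Markovnikov HBr across the vinyl group → one-flask vinylation and 6-endo radical cyclisation → hydrolysis.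
3. Enabling feature: the exocyclic C6=C(CH3)2 double bond next to C1–H. Its allylic 1,3-strain holds the C1 arm axial, so a C3 radical (born from the vinyl group on quaternary C2) can only close onto C4 with its methyl equatorial.
4. Stereochemistry: C1 and C2 come from the chair Claisen transition state ((E)-alkene, Z(O)-boron enolate, chiral boron controller for the absolute sense); C3 comes from the ring closure, from either bromide epimer.

Key step: step 9

Assumption: the (S,S)-configured boron controller is taken to deliver the (2S,3R) acid 11; if the sense of induction proves opposite, its (R,R)-antipode is used with no other change.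

**Route**

Step 1
Reactants: 1 indole; 2 propargyl bromide (3-bromoprop-1-yne)
Product: 3 3-(prop-2-yn-1-yl)-1H-indole
Conditions: Zn(OTf)2 (0.6 equiv), Bu4NI (0.5 equiv), i-Pr2NEt, toluene, 23 °C
Reagents that add atoms: none
Why: Zinc-mediated Friedel–Crafts-type C3-alkylation of the free indole with a reactive propargylic bromide should favour C3 over N because the N-zincated indole reacts as an enamine.

Step 2
Reactants: 3 3-(prop-2-yn-1-yl)-1H-indole
Product: 5 3-(prop-2-yn-1-yl)-1-tosyl-1H-indole, via sodium indolide 4 (not isolated)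
Conditions: NaH (1.05 equiv), THF, 0 °C; then TsCl, 0 to 23 °C
Reagents that add atoms: p-toluenesulfonyl chloride, Cc1ccc(cc1)S(=O)(=O)Cl
Why: N-Sulfonylation of the indolide protects N–H and deactivates the indole toward the boron bromide, triflating agent and radicals used later.

Step 3
Reactants: 5 3-(prop-2-yn-1-yl)-1-tosyl-1H-indole
Product: 7 (2E)-3-methyl-4-(1-tosyl-1H-indol-3-yl)but-2-en-1-ol, via alkenylalane 6 (not isolated)
Conditions: Me3Al, Cp2ZrCl2 (20 mol%), CH2Cl2, 0 to 23 °C; then n-BuLi, THF, −78 °C; (CH2O)n, −78 to 23 °C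
Reagents that add atoms: trimethylaluminium, C[Al](C)C; formaldehyde (from paraformaldehyde), C=O
Why: Zirconium-catalysed syn-carboalumination of the terminal alkyne (Negishi) puts methyl on the internal carbon, and hydroxymethylation of the alanate keeps the geometry, so the (E)-allylic alcohol should form as a single isomer.

Step 4
Reactants: 7 (2E)-3-methyl-4-(1-tosyl-1H-indol-3-yl)but-2-en-1-ol; 8 5-methoxy-5-oxopentanoic acid (monomethyl glutarate)
Product: 9 methyl (2E)-3-methyl-4-(1-tosyl-1H-indol-3-yl)but-2-en-1-yl pentanedioate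
Conditions: DCC, DMAP (cat.), CH2Cl2, 0 to 23 °C
Reagents that add atoms: none
Why: Steglich esterification joins the primary allylic alcohol and the acid under neutral conditions that leave the alkene geometry untouched.

Step 5
Reactants: 9 methyl (2E)-3-methyl-4-(1-tosyl-1H-indol-3-yl)but-2-en-1-yl pentanedioate
Product: 11 (2S,3R)-2-(3-methoxy-3-oxopropyl)-3-methyl-3-[(1-tosyl-1H-indol-3-yl)methyl]pent-4-enoic acid, via bis(boron ketene acetal) 10 (not isolated)
Conditions: (4S,5S)-2-bromo-4,5-diphenyl-1,3-bis{[3,5-bis(trifluoromethyl)phenyl]sulfonyl}-1,3,2-diazaborolidine (2.4 equiv), i-Pr2NEt, CH2Cl2, −78 °C, then 4 °C; aqueous work-up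
Reagents that add atoms: none
Why: Enantioselective boron-enolate Ireland–Claisen rearrangement: both esters are enolised but only the allyl ester can rearrange, and the chair transition state with the Z(O)-enolate (arm equatorial) and the (E)-alkene (CH2-indolyl equatorial, methyl axial) sets the C1 arm cis to the C2 methyl, while the chiral diazaborolidine selects the enolate face and thus the absolute configuration.

Step 6
Reactants: 11 (2S,3R)-2-(3-methoxy-3-oxopropyl)-3-methyl-3-[(1-tosyl-1H-indol-3-yl)methyl]pent-4-enoic acid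
Product: 13 methyl (4S)-6-methyl-4-[(2R)-2-methyl-1-(1-tosyl-1H-indol-3-yl)but-3-en-2-yl]-5-oxohept-6-enoate, via acid chloride 12 (not isolated)
Conditions: (COCl)2, DMF (cat.), CH2Cl2, 0 to 23 °C; then tributyl(prop-1-en-2-yl)stannane, PdCl2(PPh3)2 (3 mol%), toluene, 70 °C
Reagents that add atoms: oxalyl chloride, O=C(Cl)C(=O)Cl (chlorine of 12); tributyl(prop-1-en-2-yl)stannane, CCCC[Sn](CCCC)(CCCC)C(C)=C
Why: Stille acylation of the acid chloride gives the α-methylene ketone without over-addition and without base, so the α-stereocentre C1 should not epimerise.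

Step 7
Reactants: 13 methyl (4S)-6-methyl-4-[(2R)-2-methyl-1-(1-tosyl-1H-indol-3-yl)but-3-en-2-yl]-5-oxohept-6-enoate
Product: 15 methyl (4S)-6-methyl-4-[(2R)-2-methyl-1-(1-tosyl-1H-indol-3-yl)but-3-en-2-yl]-5-[(trifluoromethanesulfonyl)oxy]hept-5-enoate, via lithium enolate 14 (not isolated)
Conditions: LiBH(s-Bu)3, THF, −78 °C; then PhNTf2, −78 to 0 °C
Reagents that add atoms: N-phenylbis(trifluoromethanesulfonimide), O=S(=O)(N(c1ccccc1)S(=O)(=O)C(F)(F)F)C(F)(F)F
Why: Conjugate reduction of the β-unsubstituted enone generates the tetrasubstituted enolate regiospecifically on the isopropyl side (C1–H is never removed), and O-triflation fixes the C6=C(CH3)2 double bond as an enol triflate.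

Step 8
Reactants: 15 methyl (4S)-6-methyl-4-[(2R)-2-methyl-1-(1-tosyl-1H-indol-3-yl)but-3-en-2-yl]-5-[(trifluoromethanesulfonyl)oxy]hept-5-enoate
Product: 16 methyl (4S)-4-[(2S,3RS)-3-bromo-2-methyl-1-(1-tosyl-1H-indol-3-yl)butan-2-yl]-6-methyl-5-[(trifluoromethanesulfonyl)oxy]hept-5-enoate (both C3 epimers)
Conditions: Co(acac)2 (25 mol%), t-BuOOH (25 mol%), Et3SiH, TsBr, n-PrOH, 23 °C
Reagents that add atoms: p-toluenesulfonyl bromide, Cc1ccc(cc1)S(=O)(=O)Br
Why: Cobalt-hydride hydrogen-atom transfer to the terminal CH2 of the only electron-neutral alkene gives the secondary radical, which takes bromine from TsBr (Markovnikov hydrobromination), and the epimer mixture is harmless because the centre is re-formed as a radical in step 9.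

Step 9
Reactants: 16 methyl (4S)-4-[(2S,3RS)-3-bromo-2-methyl-1-(1-tosyl-1H-indol-3-yl)butan-2-yl]-6-methyl-5-[(trifluoromethanesulfonyl)oxy]hept-5-enoate
Product: 18 methyl 3-{(1S,2R,3R)-2,3-dimethyl-6-(propan-2-ylidene)-2-[(1-tosyl-1H-indol-3-yl)methyl]cyclohexyl}propanoate, via diene bromide 17 (not isolated)
Conditions: vinylzinc bromide, Pd(PPh3)4 (5 mol%), THF, 50 °C; then MeOH (1 equiv), toluene, (Me3Si)3SiH, t-C12H25SH (10 mol%), AIBN, 80 °C, same flask
Reagents that add atoms: vinylzinc bromide, C=C[Zn]Br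
Why: Zerovalent palladium inserts into the C6–OTf bond and Negishi coupling with the vinylzinc reagent forms C5–C6, giving the 2-substituted 1,3-diene 17; on heating, the silyl radical abstracts bromine from either C3 epimer and the secondary C3 radical adds to the diene terminus C4, after which the thiol/silane delivers hydrogen to the allyl radical at the ring carbon C5, leaving the exocyclic tetrasubstituted alkene. The closest known reaction types are the Negishi coupling of enol triflates and silane-mediated 6-endo radical cyclisation onto 1,3-dienes. The ring closes in the 6-endo-trig mode. The new stereocentre C3 is controlled by allylic 1,3-strain: the isopropylidene methyl forces the C1 arm axial in the chair transition state, so the C3 methyl must sit equatorial, trans to the arm and cis to the CH2-indolyl group, and the step is stereoconvergent. The step needs 6-endo over 5-exo closure, which is secured because attack at the diene terminus gives a stabilised allyl radical whereas 5-exo attack would give a primary radical. It also needs hydrogen delivery at C5 and not at the tertiary terminus, which is favoured by the lower hindrance of C5 and by formation of the more substituted alkene.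

Step 10
Reactants: 18 methyl 3-{(1S,2R,3R)-2,3-dimethyl-6-(propan-2-ylidene)-2-[(1-tosyl-1H-indol-3-yl)methyl]cyclohexyl}propanoate
Product: 19 suaveolindole, 3-[(1S,2R,3R)-2-(1H-indol-3-ylmethyl)-2,3-dimethyl-6-(propan-2-ylidene)cyclohexyl]propanoic acid
Conditions: KOH, MeOH/THF/H2O, 65 °C; then aqueous citric acid to pH 4–5
Reagents that add atoms: potassium hydroxide, [K+].[OH-] (oxygen of the carboxylic acid)
Why: Saponification of the methyl ester and basic cleavage of the indole N-sulfonyl group occur together, and no stereocentre is adjacent to a carbonyl group, so nothing can epimerise; strong acid is avoided to protect the alkene and the free indole.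

**Compound list**

1 | indole | c1ccc2[nH]ccc2c1 | starting material
2 | propargyl bromide (3-bromoprop-1-yne) | C#CCBr | starting material
3 | 3-(prop-2-yn-1-yl)-1H-indole | C#CCc1c[nH]c2ccccc12 | intermediate
4 | sodium 3-(prop-2-yn-1-yl)indol-1-ide | [Na+].C#CCc1c[n-]c2ccccc12 | intermediate (not isolated)
5 | 3-(prop-2-yn-1-yl)-1-tosyl-1H-indole | C#CCc1cn(S(=O)(=O)c2ccc(C)cc2)c2ccccc12 | intermediate
6 | dimethyl[(1E)-2-methyl-3-(1-tosyl-1H-indol-3-yl)prop-1-en-1-yl]alane | C[Al](C)/C=C(\C)Cc1cn(S(=O)(=O)c2ccc(C)cc2)c2ccccc12 | intermediate (not isolated)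
7 | (2E)-3-methyl-4-(1-tosyl-1H-indol-3-yl)but-2-en-1-ol | OC/C=C(\C)Cc1cn(S(=O)(=O)c2ccc(C)cc2)c2ccccc12 | intermediate
8 | 5-methoxy-5-oxopentanoic acid (monomethyl glutarate) | COC(=O)CCCC(=O)O | starting material
9 | methyl (2E)-3-methyl-4-(1-tosyl-1H-indol-3-yl)but-2-en-1-yl pentanedioate | COC(=O)CCCC(=O)OC/C=C(\C)Cc1cn(S(=O)(=O)c2ccc(C)cc2)c2ccccc12 | intermediate
10 | bis(boron ketene acetal) of 9, each enolate oxygen bound to the (4S,5S)-diazaborolidine, Z(O) geometry at the allyl ester | COC(OB1N(S(=O)(=O)c2cc(C(F)(F)F)cc(C(F)(F)F)c2)[C@@H](c2ccccc2)[C@H](c2ccccc2)N1S(=O)(=O)c1cc(C(F)(F)F)cc(C(F)(F)F)c1)=CC/C=C(\OB1N(S(=O)(=O)c2cc(C(F)(F)F)cc(C(F)(F)F)c2)[C@@H](c2ccccc2)[C@H](c2ccccc2)N1S(=O)(=O)c1cc(C(F)(F)F)cc(C(F)(F)F)c1)OC/C=C(\C)Cc1cn(S(=O)(=O)c2ccc(C)cc2)c2ccccc12 | intermediate (not isolated)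
11 | (2S,3R)-2-(3-methoxy-3-oxopropyl)-3-methyl-3-[(1-tosyl-1H-indol-3-yl)methyl]pent-4-enoic acid | OC(=O)[C@@H](CCC(=O)OC)[C@](C)(Cc1cn(S(=O)(=O)c2ccc(C)cc2)c2ccccc12)C=C | intermediate
12 | (2S,3R)-2-(3-methoxy-3-oxopropyl)-3-methyl-3-[(1-tosyl-1H-indol-3-yl)methyl]pent-4-enoyl chloride | ClC(=O)[C@@H](CCC(=O)OC)[C@](C)(Cc1cn(S(=O)(=O)c2ccc(C)cc2)c2ccccc12)C=C | intermediate (not isolated)
13 | methyl (4S)-6-methyl-4-[(2R)-2-methyl-1-(1-tosyl-1H-indol-3-yl)but-3-en-2-yl]-5-oxohept-6-enoate | CC(=C)C(=O)[C@@H](CCC(=O)OC)[C@](C)(Cc1cn(S(=O)(=O)c2ccc(C)cc2)c2ccccc12)C=C | intermediate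
14 | lithium enolate of the isopropyl ketone from 13 (tetrasubstituted, oxygen on C6) | [Li+].CC(C)=C([O-])[C@@H](CCC(=O)OC)[C@](C)(Cc1cn(S(=O)(=O)c2ccc(C)cc2)c2ccccc12)C=C | intermediate (not isolated)
15 | methyl (4S)-6-methyl-4-[(2R)-2-methyl-1-(1-tosyl-1H-indol-3-yl)but-3-en-2-yl]-5-[(trifluoromethanesulfonyl)oxy]hept-5-enoate | CC(C)=C(OS(=O)(=O)C(F)(F)F)[C@@H](CCC(=O)OC)[C@](C)(Cc1cn(S(=O)(=O)c2ccc(C)cc2)c2ccccc12)C=C | intermediate
16 | methyl (4S)-4-[(2S,3RS)-3-bromo-2-methyl-1-(1-tosyl-1H-indol-3-yl)butan-2-yl]-6-methyl-5-[(trifluoromethanesulfonyl)oxy]hept-5-enoate | CC(C)=C(OS(=O)(=O)C(F)(F)F)[C@@H](CCC(=O)OC)[C@](C)(Cc1cn(S(=O)(=O)c2ccc(C)cc2)c2ccccc12)C(C)Br | intermediate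
17 | methyl (4R)-4-[(2S,3RS)-3-bromo-2-methyl-1-(1-tosyl-1H-indol-3-yl)butan-2-yl]-5-(propan-2-ylidene)hept-6-enoate | CC(C)=C(C=C)[C@@H](CCC(=O)OC)[C@](C)(Cc1cn(S(=O)(=O)c2ccc(C)cc2)c2ccccc12)C(C)Br | intermediate (not isolated)
18 | methyl 3-{(1S,2R,3R)-2,3-dimethyl-6-(propan-2-ylidene)-2-[(1-tosyl-1H-indol-3-yl)methyl]cyclohexyl}propanoate | CC(C)=C1CC[C@@H](C)[C@@](C)(Cc2cn(S(=O)(=O)c3ccc(C)cc3)c3ccccc23)[C@@H]1CCC(=O)OC | intermediate
19 | suaveolindole, 3-[(1S,2R,3R)-2-(1H-indol-3-ylmethyl)-2,3-dimethyl-6-(propan-2-ylidene)cyclohexyl]propanoic acid | CC(C)=C1CC[C@@H](C)[C@@](C)(Cc2c[nH]c3ccccc23)[C@@H]1CCC(=O)O | target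

**Step count and risks**

Total step count: 10. Longest linear sequence: 10 steps (from indole).

Steps most likely to fail:

Step 9. Hydrogen may be delivered to the tertiary end of the allyl radical, giving the ring alkene; 5-exo closure may compete; or palladium carried over from the first stage may disturb the silane chain. Fallback: set out from enol triflate 15, which also bypasses step 8. Stille coupling with tributyl[1-(phenylsulfonyl)ethenyl]stannane (Pd(PPh3)4, CuI, LiCl, THF, 60 °C) should give methyl (4S)-4-[(2R)-2-methyl-1-(1-tosyl-1H-indol-3-yl)but-3-en-2-yl]-6-(phenylsulfonyl)-5-(propan-2-ylidene)hept-6-enoate F1. Its electron-poor vinyl sulfone does not accept a hydrogen atom, so Fe(acac)3 and PhSiH3 in EtOH/THF can generate the C3 radical directly from the vinyl group. A 6-endo Giese closure under the same allylic-strain control, followed by reduction and protonation at the sulfonyl-bearing carbon, should give the cyclic allylic sulfone methyl 3-{(1S,2R,3R)-2,3-dimethyl-5-(phenylsulfonyl)-6-(propan-2-ylidene)-2-[(1-tosyl-1H-indol-3-yl)methyl]cyclohexyl}propanoate F2. Reductive desulfonylation with Pd(PPh3)4 and LiBHEt3, in which hydride enters at the less substituted allyl terminus, comes back to the route at 18.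

Step 8. Hydrogen-atom transfer to the hindered vinyl group may be slow, bromine capture incomplete, or HBr may be lost on handling. Fallback: from 15, Mukaiyama hydration (Co(acac)2, PhSiH3, O2, THF) should give the secondary alcohol methyl (4S)-4-[(2S,3RS)-3-hydroxy-2-methyl-1-(1-tosyl-1H-indol-3-yl)butan-2-yl]-6-methyl-5-[(trifluoromethanesulfonyl)oxy]hept-5-enoate F3. Acylation with 1,1′-thiocarbonyldiimidazole and DMAP gives the O-(imidazol-1-ylthiocarbonyl) derivative F4. Under the conditions of step 9, vinylation gives the corresponding diene imidazolide F5 (not isolated), and Barton–McCombie-type C–O homolysis feeds the same C3 radical, coming back to the route at 18.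

Step 5. Enolisation of the diester by the boron bromide may be incomplete or unselective, eroding enantiomeric and diastereomeric purity. Fallback: from 9, KHMDS (2.3 equiv) and TMSCl in THF/DMPU at −78 °C should give the bis(trimethylsilyl ketene acetal) F6, which rearranges on warming to 23 °C through the same chair. Work-up gives the racemic (2S*,3R*)-2-(3-methoxy-3-oxopropyl)-3-methyl-3-[(1-tosyl-1H-indol-3-yl)methyl]pent-4-enoic acid F7. Resolution by crystallisation of the 1-phenylethylammonium salt of the (2S,3R) acid F8 (using whichever amine enantiomer crystallises with this acid), then acidification, comes back to the route at 11.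

**Further compounds**

F1 | step 9 | methyl (4S)-4-[(2R)-2-methyl-1-(1-tosyl-1H-indol-3-yl)but-3-en-2-yl]-6-(phenylsulfonyl)-5-(propan-2-ylidene)hept-6-enoate | CC(C)=C(C(=C)S(=O)(=O)c1ccccc1)[C@@H](CCC(=O)OC)[C@](C)(Cc1cn(S(=O)(=O)c2ccc(C)cc2)c2ccccc12)C=C
F2 | step 9 | methyl 3-{(1S,2R,3R)-2,3-dimethyl-5-(phenylsulfonyl)-6-(propan-2-ylidene)-2-[(1-tosyl-1H-indol-3-yl)methyl]cyclohexyl}propanoate (C5 epimers) | CC(C)=C1C(S(=O)(=O)c2ccccc2)C[C@@H](C)[C@@](C)(Cc2cn(S(=O)(=O)c3ccc(C)cc3)c3ccccc23)[C@@H]1CCC(=O)OC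
F3 | step 8 | methyl (4S)-4-[(2S,3RS)-3-hydroxy-2-methyl-1-(1-tosyl-1H-indol-3-yl)butan-2-yl]-6-methyl-5-[(trifluoromethanesulfonyl)oxy]hept-5-enoate | CC(C)=C(OS(=O)(=O)C(F)(F)F)[C@@H](CCC(=O)OC)[C@](C)(Cc1cn(S(=O)(=O)c2ccc(C)cc2)c2ccccc12)C(C)O
F4 | step 8 | O-(imidazol-1-ylthiocarbonyl) derivative of F3 | CC(C)=C(OS(=O)(=O)C(F)(F)F)[C@@H](CCC(=O)OC)[C@](C)(Cc1cn(S(=O)(=O)c2ccc(C)cc2)c2ccccc12)C(C)OC(=S)n1ccnc1
F5 | step 8 | methyl 4-[3-(imidazol-1-ylthiocarbonyloxy)-2-methyl-1-(1-tosyl-1H-indol-3-yl)butan-2-yl]-5-(propan-2-ylidene)hept-6-enoate (configuration at the ester-chain carbon and the quaternary carbon as in 17) | CC(C)=C(C=C)[C@@H](CCC(=O)OC)[C@](C)(Cc1cn(S(=O)(=O)c2ccc(C)cc2)c2ccccc12)C(C)OC(=S)n1ccnc1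
F6 | step 5 | bis(trimethylsilyl ketene acetal) of 9 | COC(O[Si](C)(C)C)=CC/C=C(\O[Si](C)(C)C)OC/C=C(\C)Cc1cn(S(=O)(=O)c2ccc(C)cc2)c2ccccc12
F7 | step 5 | racemic (2S*,3R*)-2-(3-methoxy-3-oxopropyl)-3-methyl-3-[(1-tosyl-1H-indol-3-yl)methyl]pent-4-enoic acid (one enantiomer drawn) | OC(=O)[C@@H](CCC(=O)OC)[C@](C)(Cc1cn(S(=O)(=O)c2ccc(C)cc2)c2ccccc12)C=C
F8 | step 5 | 1-phenylethylammonium (2S,3R)-2-(3-methoxy-3-oxopropyl)-3-methyl-3-[(1-tosyl-1H-indol-3-yl)methyl]pent-4-enoate (hand of the amine not drawn) | CC([NH3+])c1ccccc1.[O-]C(=O)[C@@H](CCC(=O)OC)[C@](C)(Cc1cn(S(=O)(=O)c2ccc(C)cc2)c2ccccc12)C=C
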